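A level of chains below full yield is easily read as a stalled polymerisation, yet a side reaction with a finite charge can give the same picture.

| flask | solid monomer | protic impurity | initiator | remark | time |
|---|---|---|---|---|---|
| alpha | 0.20 M | 0.020 M | 1 mM (in portions, 3) | the very flask that is asked about, followed so far; portions every 2.5 h |  |
| gamma | 0.20 M | 0.020 M | 0.67 mM (in portions, 3) | run made earlier; portions every 2.5 h |  |
| flask | 0.20 M | 0.0200 M | 1.0 mM (in portions, 3) | the portions of initiator follow each other after 2.5 h, the first at the start | 15 d |

| run | time / d | solid monomer / % | monomer in chains / % |
|---|---|---|---|
| alpha | 0.250 | 50 | 1 |
| alpha | 0.417 | 43 | 7 |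
| alpha | 0.833 | 10 | 37 |
| alpha | 1.67 | 0 | 84 |
| alpha | 3.00 | 0 | 92 |
| gamma | 1.25 | 0 | 52 |
| gamma | 2.50 | 0 | 89 |
| gamma | 4.00 | 0 | 95 |
| gamma | 8.00 | 1 | 94 |
| gamma | 15.0 | 0 | 91 |

(each reading ± 1.5 percentage points)

- which holds at 15 d: what has brought the reaction to rest, or that it has not come to rest (for what has run out or reacted, a solid counts together with what of it has only dissolved) (all of the solid monomer has reacted / forward and back rates have come level / it is still moving / no working catalyst is left)
- part of the solid monomer that has turned into other species by 15 d (what has only dissolved does not count)
- how much monomer in chains there is at 15 d, in percent of the solid monomer charged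

- given per volume of solution although it is solid: solid monomer
- the earlier runs were read with a standard deviation of 1.5 percentage points
- what may be going on: free monomer + living end -> monomer in chains + living end; free monomer + initiator -> living end + monomer in chains; solid monomer <-> free monomer; protic impurity + free monomer -> quenched substrate
- at the start none of the solid monomer is in solution
- what has only dissolved of solid monomer counts as not reacted
- the reaction counts as stopped when no species that holds the solid monomer changes by six tenths of a point or more over the second half of the time

The quantity to carry is the quench ceiling, the charged protic impurity as a fraction of the charged solid monomer, which is the stoichiometric limit of the quenched substrate at one impurity per monomer. Here it is 10.0%. Once solid and free monomer have both gone, and if chains do not decay, chains can stand no lower than 90.0% of the charge.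

1. In alpha, the flask asked about, the solid falls to 50% by 0.250 d while chains read 1%, so the chain curve starts nearly flat.

2. Chains overtake solid in alpha between 0.417 d and 0.833 d: 7% against 43%, then 37% against 10%.

3. The knee in alpha lies near 1.67 d, where solid reads 0% and chains 84%.

4. The level in alpha reads 92% at 3.00 d. That leaves a gap of 8.00%, smaller than the ceiling. Gamma has the same ceiling and reads 95%, 94% and 91% from 4.00 d to 15.0 d.

5. The reckoning here commits to a level at or above 90.0% in alpha.

The forecast says all of the solid monomer has reacted, with conversion 100% (99% to 100%) and chains 93% (91% to 95%), the shortfall being “monomer lost to the protic impurity, which could take at most 10%”.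

The flask gives: all of the solid monomer has reacted, with conversion 100% and chains 91.7%, inside the forecast's range.

    free monomer + living end → monomer in chains + living end, rate k1*[living end]*[free monomer] (k = 125 /M/h)
    free monomer + initiator → living end + monomer in chains (k = 0.687 /M/h)
    solid monomer ⇌ free monomer, rate k3*(cs3 - [free monomer]) while solid is left; crystals form when [free monomer] > cs3 (solubility = 0.0950 M, k = 1.12 /h)
    protic impurity + free monomer → quenched substrate (k = 0.629 /M/h)

Quenched substrate stands at 8.35% at 15.0 d, which fills 83.5% of the ceiling, and chains lie above the floor.

The neighbour flask, the same recipe with 0.080 M of solid monomer, has a ceiling of 25.0%, which puts its floor at 75.0%. That neighbour flask gives chains 84.1% and quenched substrate 15.9%, which is 63.6% of its ceiling.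

The numbers in the tables are simulated on assumed constants; scatter was added.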